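**Plan**

1. Cuts: (a) the bond from the enone α-carbon to the heptenyl group (Suzuki); (b) both ring bonds of that same α-carbon, C(=O)–C and C=C(CH2OH), which removes it from the six-membered carbocycle and leaves a cyclopentanone; (c) the C–CH2OH bond (aldol), the two epoxide C–O bonds, the side-chain C=C (cross-metathesis) and the ring–CH2 bond (Stille).
2. Enabling feature: in the carbocycle the heptenyl carbon lies between the ketone carbon and the hydroxymethyl carbon, and the other α-carbon is the fully substituted epoxide carbon. The epoxycyclopentanone can therefore enolise in one direction only, and a carbon inserted into that enol ether C=C lands at the heptenyl position as a vinyl bromide.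
3. Forward: the five-membered carbocycle is bought; the side chain is joined (iodination, Stille, metathesis); the epoxide ring is made; hydroxymethylation and silylation give the enol ether; a bromoform carbon enlarges the ring from five to six; the heptenyl group is joined last; one acid step frees diol and acid.
4. Stereochemistry: the carbinol centre is bought in (S)-4-silyloxycyclopentenone. Luche reduction relays it to a cis helper carbinol, whose hydroxyl directs the epoxidation that sets both epoxide centres in one event on the face of the silyloxy group; the helper is then oxidised to the ketone.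

Key step: step 9

Assumption: (S)-4-(tert-butyldimethylsilyloxy)cyclopent-2-en-1-one is taken as a catalogue compound in enantiopure form. Abbreviations: TBS = tert-butyldimethylsilyl, TES = triethylsilyl, TBSO/TESO = the corresponding silyloxy groups.

**Step 1**
Reactants: 1 (S)-4-(TBSO)cyclopent-2-en-1-one
Product: 2 (S)-2-iodo-4-(TBSO)cyclopent-2-en-1-one
Conditions: I2, pyridine/CH2Cl2 (1:1), 0 °C → rt
Reagents that add atoms: iodine, II
Why: α-Iodination of the enone by conjugate addition of pyridine, iodination of the enolate and elimination (Baylis–Hillman-type mechanism) should place iodine on the α-carbon without touching the silyloxy stereocentre.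

**Step 2**
Reactants: 2 (S)-2-iodo-4-(TBSO)cyclopent-2-en-1-one; 3 allyltributylstannane
Product: 4 (S)-2-allyl-4-(TBSO)cyclopent-2-en-1-one
Conditions: Pd2(dba)3 (2.5 mol%), AsPh3, CuI, NMP, rt → 40 °C
Reagents that add atoms: allyltributylstannane, C=CC[Sn](CCCC)(CCCC)CCCC
Why: Stille coupling (oxidative addition of zerovalent palladium into the activated C–I bond, copper-assisted allyl transfer from tin, reductive elimination) should give the 2-allyl enone under neutral conditions that leave the β-silyloxy ketone intact.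

**Step 3**
Reactants: 4 (S)-2-allyl-4-(TBSO)cyclopent-2-en-1-one; 5 tert-butyl methacrylate
Product: 6 tert-butyl (E)-2-methyl-4-[(S)-5-oxo-3-(TBSO)cyclopent-1-en-1-yl]but-2-enoate
Conditions: 5 (8 equiv), second-generation Hoveyda–Grubbs catalyst RuCl2(H2IMes)(=CH-C6H4-2-OiPr) (5 mol%), 1,4-benzoquinone (10 mol%), CH2Cl2, 40 °C
Reagents that add atoms: tert-butyl methacrylate, CC(=C)C(=O)OC(C)(C)C
Why: Olefin cross-metathesis of the terminal alkene with the 1,1-disubstituted acrylate should give the thermodynamically favoured E trisubstituted enoate, the electron-poor trisubstituted enone alkene being inert and benzoquinone suppressing isomerisation of the skipped diene.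

**Step 4**
Reactants: 6 tert-butyl (E)-2-methyl-4-[(S)-5-oxo-3-(TBSO)cyclopent-1-en-1-yl]but-2-enoate
Product: 7 tert-butyl (E)-4-[(3S,5R)-5-hydroxy-3-(TBSO)cyclopent-1-en-1-yl]-2-methylbut-2-enoate
Conditions: NaBH4, CeCl3·7H2O, MeOH, −78 °C
Reagents that add atoms: none
Why: Luche 1,2-reduction should deliver hydride to the ketone face opposite the silyloxy group, so the new carbinol is cis to it, while the enoate is not reduced.

**Step 5**
Reactants: 7 tert-butyl (E)-4-[(3S,5R)-5-hydroxy-3-(TBSO)cyclopent-1-en-1-yl]-2-methylbut-2-enoate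
Product: 8 tert-butyl (E)-4-[(1R,2R,4S,5S)-2-hydroxy-4-(TBSO)-6-oxabicyclo[3.1.0]hexan-1-yl]-2-methylbut-2-enoate
Conditions: VO(acac)2 (5 mol%), t-BuOOH (decane), CH2Cl2, 0 °C → rt
Reagents that add atoms: tert-butyl hydroperoxide, CC(C)(C)OO
Why: Vanadium-catalysed hydroxyl-directed epoxidation should transfer oxygen to the ring alkene from the face of the allylic hydroxyl, setting both epoxide stereocentres at once syn to the carbinol and hence syn to the silyloxy group, with the electron-poor enoate left alone.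

**Step 6**
Reactants: 8 tert-butyl (E)-4-[(1R,2R,4S,5S)-2-hydroxy-4-(TBSO)-6-oxabicyclo[3.1.0]hexan-1-yl]-2-methylbut-2-enoate
Product: 9 tert-butyl (E)-2-methyl-4-[(1S,4S,5S)-2-oxo-4-(TBSO)-6-oxabicyclo[3.1.0]hexan-1-yl]but-2-enoate
Conditions: Dess–Martin periodinane, pyridine, CH2Cl2, 0 °C → rt
Reagents that add atoms: none
Why: Dess–Martin oxidation under buffered conditions should convert the helper carbinol into the ketone without epimerisation or loss of the β-silyloxy group, leaving the epoxide and silyloxy stereocentres as set.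

**Step 7**
Reactants: 9 tert-butyl (E)-2-methyl-4-[(1S,4S,5S)-2-oxo-4-(TBSO)-6-oxabicyclo[3.1.0]hexan-1-yl]but-2-enoate; 10 formaldehyde
Product: 12 tert-butyl (E)-4-[(1S,4S,5S)-3-(hydroxymethyl)-2-oxo-4-(TBSO)-6-oxabicyclo[3.1.0]hexan-1-yl]-2-methylbut-2-enoate, via lithium enolate 11 (not isolated)
Conditions: LiN(SiMe3)2 (1.1 equiv), THF, −78 °C; HCHO (monomer from cracked paraformaldehyde), −78 °C; AcOH quench at −78 °C
Reagents that add atoms: formaldehyde, C=O
Why: Aldol hydroxymethylation of a regiodefined lithium enolate (only the CH2 α-carbon carries protons, the other α-carbon being the quaternary epoxide carbon) should work if low temperature and fast trapping by formaldehyde outrun loss of the β-silyloxy group; the new stereocentre is uncontrolled and becomes sp2 in step 8.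

**Step 8**
Reactants: 12 tert-butyl (E)-4-[(1S,4S,5S)-3-(hydroxymethyl)-2-oxo-4-(TBSO)-6-oxabicyclo[3.1.0]hexan-1-yl]-2-methylbut-2-enoate
Product: 13 tert-butyl (E)-2-methyl-4-[(1S,4S,5S)-4-(TBSO)-2-(TESO)-3-(TESO-methyl)-6-oxabicyclo[3.1.0]hex-2-en-1-yl]but-2-enoate
Conditions: TESOTf (2.5 equiv), Et3N (5 equiv), CH2Cl2, −78 → −20 °C; NaHCO3 work-up; Et3N-deactivated silica
Reagents that add atoms: triethylsilyl trifluoromethanesulfonate, CC[Si](CC)(CC)OS(=O)(=O)C(F)(F)F
Why: Soft enolisation should silylate the primary hydroxyl and the ketone oxygen and remove the only α-proton, giving a single tetrasubstituted silyl enol ether without a metal enolate that could expel the β-silyloxy groups, while low temperature and excess amine spare the tert-butyl ester and the epoxide.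

**Step 9**
Reactants: 13 tert-butyl (E)-2-methyl-4-[(1S,4S,5S)-4-(TBSO)-2-(TESO)-3-(TESO-methyl)-6-oxabicyclo[3.1.0]hex-2-en-1-yl]but-2-enoate; 14 bromoform
Product: 16 tert-butyl (E)-4-[(1S,5S,6S)-3-bromo-2-oxo-5-(TBSO)-4-(TESO-methyl)-7-oxabicyclo[4.1.0]hept-3-en-1-yl]-2-methylbut-2-enoate, via dibromocyclopropane adduct 15 (not isolated)
Conditions: CHBr3 (3 equiv), KOtBu (2.5 equiv), pentane, −40 → −15 °C; pH 7 buffer; then CH2Cl2/sat. aq NaHCO3, rt
Reagents that add atoms: bromoform, BrC(Br)Br
Why: Dibromocarbene, released from bromoform by tert-butoxide, should add in a concerted [2+1] fashion to the electron-rich tetrasubstituted enol ether C=C of 13 and close the transient cyclopropane of 15; on warming, the bromide endo to the five-membered ring ionises with disrotatory 2π-electrocyclic opening of the cyclopropane, pushed by the silyloxy oxygen, so that the bond shared by the two rings breaks and the five-membered carbocycle becomes the six-membered one as an O-silylated 2-bromoenone that bromide desilylates. The closest known reaction type is the one-carbon ring expansion of cycloalkanone silyl enol ethers with dihalocarbenes to 2-halocycloalk-2-enones. No ring of the product is closed by cyclisation: the six-membered ring arises by enlargement through cleavage of the internal bicyclo[3.1.0]hexane bond, and the only ring closed on the way is the cyclopropane, by carbene cycloaddition. No lasting stereocentre is created, because both cyclopropane carbons end as sp2 carbons of the enone and attack on either face converges on 16, while the silyloxy carbon and the two epoxide carbons are spectators. The step needs regiocontrol of the inserted carbon, fixed in 13 because the ketone could enolise only toward the hydroxymethyl-bearing carbon, and chemoselectivity for the enol ether over the side-chain alkene, secured by the electrophilic carbene preferring the electron-rich enol ether to the electron-poor enoate. Carbene transfer at low temperature followed by buffered warming should keep tert-butoxide away from the base-sensitive bromoenone.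

**Step 10**
Reactants: 16 tert-butyl (E)-4-[(1S,5S,6S)-3-bromo-2-oxo-5-(TBSO)-4-(TESO-methyl)-7-oxabicyclo[4.1.0]hept-3-en-1-yl]-2-methylbut-2-enoate; 17 (E)-hept-1-enylboronic acid
Product: 18 tert-butyl (E)-4-[(1S,5S,6S)-3-[(E)-hept-1-enyl]-2-oxo-5-(TBSO)-4-(TESO-methyl)-7-oxabicyclo[4.1.0]hept-3-en-1-yl]-2-methylbut-2-enoate
Conditions: Pd(OAc)2 (5 mol%), SPhos (10 mol%), K3PO4, THF/H2O (10:1), 40 °C
Reagents that add atoms: (E)-hept-1-enylboronic acid, CCCCC/C=C/B(O)O
Why: Suzuki–Miyaura coupling of the α-bromoenone, an activated vinyl bromide for oxidative addition to zerovalent palladium formed in situ, should install the heptenyl group with retention of its E geometry under a mild phosphate base that spares the epoxy enone, silyl ethers and ester.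

**Step 11**
Reactants: 18 tert-butyl (E)-4-[(1S,5S,6S)-3-[(E)-hept-1-enyl]-2-oxo-5-(TBSO)-4-(TESO-methyl)-7-oxabicyclo[4.1.0]hept-3-en-1-yl]-2-methylbut-2-enoate
Product: 19 (E)-4-[(1S,5S,6S)-3-[(E)-hept-1-enyl]-5-hydroxy-4-(hydroxymethyl)-2-oxo-7-oxabicyclo[4.1.0]hept-3-en-1-yl]-2-methylbut-2-enoic acid
Conditions: TFA/H2O (9:1), CH2Cl2, 0 °C → rt; toluene azeotrope; pH 7 buffer work-up
Reagents that add atoms: none
Why: Acidolysis should cleave the tert-butyl ester with loss of 2-methylpropene and hydrolyse both silyl ethers, the epoxide being shielded from opening because its α-carbon is fully substituted and next to the ketone, so no stereocentre is affected.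

**Compound list**

1 | (S)-4-(tert-butyldimethylsilyloxy)cyclopent-2-en-1-one | O=C1C[C@H](O[Si](C)(C)C(C)(C)C)C=C1 | starting material
2 | (S)-2-iodo-4-(TBSO)cyclopent-2-en-1-one | O=C1C[C@H](O[Si](C)(C)C(C)(C)C)C=C1I | intermediate
3 | allyltributylstannane | C=CC[Sn](CCCC)(CCCC)CCCC | starting material
4 | (S)-2-allyl-4-(TBSO)cyclopent-2-en-1-one | O=C1C[C@H](O[Si](C)(C)C(C)(C)C)C=C1CC=C | intermediate
5 | tert-butyl methacrylate | CC(=C)C(=O)OC(C)(C)C | starting material
6 | tert-butyl (E)-2-methyl-4-[(S)-5-oxo-3-(TBSO)cyclopent-1-en-1-yl]but-2-enoate | O=C1C[C@H](O[Si](C)(C)C(C)(C)C)C=C1C/C=C(\C)C(=O)OC(C)(C)C | intermediate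
7 | tert-butyl (E)-4-[(3S,5R)-5-hydroxy-3-(TBSO)cyclopent-1-en-1-yl]-2-methylbut-2-enoate (OH cis to OTBS) | C1[C@H](O[Si](C)(C)C(C)(C)C)C=C(C/C=C(\C)C(=O)OC(C)(C)C)[C@@H]1O | intermediate
8 | tert-butyl (E)-4-[(1R,2R,4S,5S)-2-hydroxy-4-(TBSO)-6-oxabicyclo[3.1.0]hexan-1-yl]-2-methylbut-2-enoate (OH, epoxide O and OTBS on one face) | C1[C@H](O[Si](C)(C)C(C)(C)C)[C@@H]2O[C@]2(C/C=C(\C)C(=O)OC(C)(C)C)[C@@H]1O | intermediate
9 | tert-butyl (E)-2-methyl-4-[(1S,4S,5S)-2-oxo-4-(TBSO)-6-oxabicyclo[3.1.0]hexan-1-yl]but-2-enoate | C1[C@H](O[Si](C)(C)C(C)(C)C)[C@@H]2O[C@]2(C/C=C(\C)C(=O)OC(C)(C)C)C1=O | intermediate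
10 | formaldehyde (commercial as paraformaldehyde, cracked to the monomer before use) | C=O | starting material
11 | lithium enolate of 9, lithium (1S,4S,5S)-1-[(E)-4-tert-butoxy-3-methyl-4-oxobut-2-enyl]-4-(TBSO)-6-oxabicyclo[3.1.0]hex-2-en-2-olate | C1[C@H](O[Si](C)(C)C(C)(C)C)[C@@H]2O[C@]2(C/C=C(\C)C(=O)OC(C)(C)C)C=1[O-].[Li+] | intermediate (not isolated)
12 | tert-butyl (E)-4-[(1S,4S,5S)-3-(hydroxymethyl)-2-oxo-4-(TBSO)-6-oxabicyclo[3.1.0]hexan-1-yl]-2-methylbut-2-enoate (epimers at the hydroxymethyl carbon) | OCC1[C@H](O[Si](C)(C)C(C)(C)C)[C@@H]2O[C@]2(C/C=C(\C)C(=O)OC(C)(C)C)C1=O | intermediate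
13 | tert-butyl (E)-2-methyl-4-[(1S,4S,5S)-4-(TBSO)-2-(TESO)-3-(TESO-methyl)-6-oxabicyclo[3.1.0]hex-2-en-1-yl]but-2-enoate | C1(CO[Si](CC)(CC)CC)[C@H](O[Si](C)(C)C(C)(C)C)[C@@H]2O[C@]2(C/C=C(\C)C(=O)OC(C)(C)C)C=1O[Si](CC)(CC)CC | intermediate
14 | bromoform | BrC(Br)Br | starting material
15 | tert-butyl (E)-4-[7,7-dibromo-5-(TBSO)-1-(TESO)-6-(TESO-methyl)-3-oxatricyclo[4.1.0.0(2,4)]heptan-2-yl]-2-methylbut-2-enoate (epoxide and silyloxy centres as in 13; cyclopropane on either face) | BrC1(Br)C2(CO[Si](CC)(CC)CC)[C@H](O[Si](C)(C)C(C)(C)C)[C@@H]3O[C@]3(C/C=C(\C)C(=O)OC(C)(C)C)C12O[Si](CC)(CC)CC | intermediate (not isolated)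
16 | tert-butyl (E)-4-[(1S,5S,6S)-3-bromo-2-oxo-5-(TBSO)-4-(TESO-methyl)-7-oxabicyclo[4.1.0]hept-3-en-1-yl]-2-methylbut-2-enoate | BrC1=C(CO[Si](CC)(CC)CC)[C@H](O[Si](C)(C)C(C)(C)C)[C@@H]2O[C@]2(C/C=C(\C)C(=O)OC(C)(C)C)C1=O | intermediate
17 | (E)-hept-1-enylboronic acid | CCCCC/C=C/B(O)O | starting material
18 | tert-butyl (E)-4-[(1S,5S,6S)-3-[(E)-hept-1-enyl]-2-oxo-5-(TBSO)-4-(TESO-methyl)-7-oxabicyclo[4.1.0]hept-3-en-1-yl]-2-methylbut-2-enoate | CCCCC/C=C/C1=C(CO[Si](CC)(CC)CC)[C@H](O[Si](C)(C)C(C)(C)C)[C@@H]2O[C@]2(C/C=C(\C)C(=O)OC(C)(C)C)C1=O | intermediate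
19 | (E)-4-[(1S,5S,6S)-3-[(E)-hept-1-enyl]-5-hydroxy-4-(hydroxymethyl)-2-oxo-7-oxabicyclo[4.1.0]hept-3-en-1-yl]-2-methylbut-2-enoic acid | CCCCC/C=C/C1=C(CO)[C@H](O)[C@@H]2O[C@]2(C/C=C(\C)C(=O)O)C1=O | target

**Step count and risks**

Total step count: 11. Longest linear sequence: 11 steps (1 → 19).

Steps most likely to fail:

Step 9. The carbene may add too slowly to the hindered tetrasubstituted enol ether, or tert-butoxide may attack the bromoenone as it forms (γ-deprotonation followed by opening of the epoxide). The fallback sets out from 13 and returns at 18. Simmons–Smith cyclopropanation with Et2Zn/CH2I2 should give the siloxycyclopropane F1. One-electron oxidation with FeCl3 in DMF should cleave its internal bond to the ring-enlarged β-chloro ketone F2, and NaOAc in MeOH should eliminate HCl to the enone F3. α-Iodination (I2, pyridine, DMAP) should then give the α-iodoenone F4, which is coupled with 17 under the conditions of step 10 to reach 18.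

Step 7. The lithium enolate may expel the β-silyloxy group or react a second time with formaldehyde. The fallback sets out from 9 and returns at 12. Soft enolisation with TMSOTf/Et3N in CH2Cl2 should give the trimethylsilyl enol ether F5 without a metal enolate, and a Mukaiyama-type hydroxymethylation with 37% aqueous formaldehyde and Yb(OTf)3 in THF should deliver 12.

Step 11. Slow hydrolysis of the hindered secondary silyl ether may leave time for acid-promoted opening of the epoxide or dehydration of the allylic carbinol. The fallback sets out from 18 and returns at 19. HF·pyridine in THF/pyridine should first remove both silyl ethers to give the diol tert-butyl ester F6, and a short exposure to anhydrous TFA in CH2Cl2 at 0 °C should then cleave only the ester to give 19.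

**Further compounds**

F1 | step 9 | siloxycyclopropane, the CH2 analogue of 15 (cyclopropane on either face) | C1C2(CO[Si](CC)(CC)CC)[C@H](O[Si](C)(C)C(C)(C)C)[C@@H]3O[C@]3(C/C=C(\C)C(=O)OC(C)(C)C)C12O[Si](CC)(CC)CC
F2 | step 9 | ring-enlarged β-chloro ketone, 4-chloro-4-(TESO-methyl)-5-(TBSO)-7-oxabicyclo[4.1.0]heptan-2-one bearing the side chain at C1 (epimers at the chlorinated carbon) | C1C(Cl)(CO[Si](CC)(CC)CC)[C@H](O[Si](C)(C)C(C)(C)C)[C@@H]2O[C@]2(C/C=C(\C)C(=O)OC(C)(C)C)C1=O
F3 | step 9 | tert-butyl (E)-2-methyl-4-[(1S,5S,6S)-2-oxo-5-(TBSO)-4-(TESO-methyl)-7-oxabicyclo[4.1.0]hept-3-en-1-yl]but-2-enoate | C1=C(CO[Si](CC)(CC)CC)[C@H](O[Si](C)(C)C(C)(C)C)[C@@H]2O[C@]2(C/C=C(\C)C(=O)OC(C)(C)C)C1=O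
F4 | step 9 | tert-butyl (E)-4-[(1S,5S,6S)-3-iodo-2-oxo-5-(TBSO)-4-(TESO-methyl)-7-oxabicyclo[4.1.0]hept-3-en-1-yl]-2-methylbut-2-enoate | IC1=C(CO[Si](CC)(CC)CC)[C@H](O[Si](C)(C)C(C)(C)C)[C@@H]2O[C@]2(C/C=C(\C)C(=O)OC(C)(C)C)C1=O
F5 | step 7 | tert-butyl (E)-2-methyl-4-[(1S,4S,5S)-4-(TBSO)-2-(trimethylsilyloxy)-6-oxabicyclo[3.1.0]hex-2-en-1-yl]but-2-enoate | C1[C@H](O[Si](C)(C)C(C)(C)C)[C@@H]2O[C@]2(C/C=C(\C)C(=O)OC(C)(C)C)C=1O[Si](C)(C)C
F6 | step 11 | tert-butyl (E)-4-[(1S,5S,6S)-3-[(E)-hept-1-enyl]-5-hydroxy-4-(hydroxymethyl)-2-oxo-7-oxabicyclo[4.1.0]hept-3-en-1-yl]-2-methylbut-2-enoate | CCCCC/C=C/C1=C(CO)[C@H](O)[C@@H]2O[C@]2(C/C=C(\C)C(=O)OC(C)(C)C)C1=O
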